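**Plan**
- Cuts, in order: the two O-benzyl helpers; the bond from the bridge CH2 on C8 of ring A to C3 of the pyrone; C2–phenyl of ring C; the chromone C2 unit (O1–C2 and C2–C3); ring A–CHO. In the pyrone, the cuts are the O1–C2 lactone bond and C5–C6.
- The bridge bond is made at the aldehyde oxidation level, in one pot, from an 8-formylflavanone, the free 4-hydroxy-2-pyrone and a hydride donor.
- Enabling feature: pyrone C3 lies between the C2 lactone carbonyl and the C4 enol OH, so it is a cyclic 1,3-dicarbonyl CH-acid. The bridge carbon sits on C8, ortho to O1 and O7 and para to O5, so its arylidene-pyrandione is a stabilised, quinone-methide-like hydride acceptor.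
- Forward order: ring A is bought and formylated first. The formyl carbon is the future bridge, and it leaves the OH between CHO and acetyl doubly chelated, so benzylation caps the other two phenols and ring C can close only next to that carbon (C8, not C6). Ring C is then closed as a chromone and arylated to the flavanone; the pyrone is made separately; union and debenzylation follow.
- Stereochemistry: the only stereocentre, C2 (S), comes from catalyst control in the conjugate addition. All later steps are neutral or weakly acidic.

Key step: step 7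

Assumption: the sense of induction of t-BuPyOx on chromone 5 is taken to match that known for β-substituted cyclic enones. This makes the (R)-ligand the one that delivers 2S. Both antipodes are commercial, and the assignment should be checked by CD before going on.

**Step 1**
Reactants: 1 1-(2,4,6-trihydroxyphenyl)ethan-1-one (phloroacetophenone, dried)
Product: 2 3-acetyl-2,4,6-trihydroxybenzaldehyde
Conditions: POCl3 (1.1 equiv), DMF, EtOAc, 0 °C to rt; then H2O, 40 °C
Reagents that add atoms: N,N-dimethylformamide CN(C)C=O; water O
Why: Vilsmeier–Haack formylation should hit the ring and not the acetyl group, because the phloroglucinol nucleus is by far the best nucleophile at 0 °C, C3 and C5 are equivalent so only one monoaldehyde is possible, and the new formyl group deactivates the ring against a second attack.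

**Step 2**
Reactants: 2 3-acetyl-2,4,6-trihydroxybenzaldehyde
Product: 3 3-acetyl-4,6-bis(benzyloxy)-2-hydroxybenzaldehyde
Conditions: BnBr (2.05 equiv), K2CO3 (2.1 equiv), DMF, 0 °C to rt
Reagents that add atoms: benzyl bromide BrCc1ccccc1
Why: Williamson etherification under hydrogen-bond control: the OH at C2 lies between formyl and acetyl, is chelated from both sides and is the most hindered, so the two outer phenoxides should be benzylated first, which leaves free exactly the oxygen that is to become O1 next to the future bridge carbon.

**Step 3**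
Reactants: 3 3-acetyl-4,6-bis(benzyloxy)-2-hydroxybenzaldehyde
Product: 5 5,7-bis(benzyloxy)-4-oxo-4H-chromene-8-carbaldehyde, via enaminone 4 (not isolated)
Conditions: DMF-DMA (3 equiv), PhMe, 90 °C; evaporate; conc. HCl, CH2Cl2, rt
Reagents that add atoms: N,N-dimethylformamide dimethyl acetal COC(OC)N(C)C
Why: Enaminone route to chromones: the amide acetal condenses only with the acetyl CH3 (the aldehyde has no α-hydrogen), and acid then drives 6-endo-trig addition of the single free phenol to the β-carbon with loss of dimethylamine, so the formyl carbon necessarily ends up on C8.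

**Step 4**
Reactants: 5 5,7-bis(benzyloxy)-4-oxo-4H-chromene-8-carbaldehyde; 6 phenylboronic acid
Product: 7 (2S)-5,7-bis(benzyloxy)-4-oxo-2-phenyl-3,4-dihydro-2H-chromene-8-carbaldehyde
Conditions: 6 (2 equiv), Pd(OCOCF3)2 (10 mol %), (R)-t-BuPyOx (12 mol %), NH4PF6 (30 mol %), H2O (5 equiv), ClCH2CH2Cl, 60 °C
Reagents that add atoms: none
Why: Pd(II)/pyridine-oxazoline-catalysed asymmetric conjugate addition of an arylboronic acid to a chromone: the C2=C3 bond inserts into a cationic Pd–phenyl species on the face left open by the tert-butyl group of the ligand, which should set C2 as S, while the base-free medium keeps the flavanone from racemising and the hindered, electron-rich aldehyde should be a much poorer acceptor than the Pd-bound enone.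

**Step 5**
Reactants: 8 ethyl 3-oxopentanoate; 9 N-methoxy-N-methylpropanamide
Product: 10 ethyl 4-methyl-3,5-dioxoheptanoate (racemic, keto–enol mixture)
Conditions: LDA (2.1 equiv, commercial solution), THF, -78 to 0 °C; 9, -78 to 0 °C; 1 M HCl
Reagents that add atoms: none
Why: γ-Acylation of a β-keto ester dianion: the more basic terminal carbanion (C4) attacks the Weinreb amide, whose chelated tetrahedral adduct survives until the quench and so prevents over-addition and proton exchange with the acidic product.

**Step 6**
Reactants: 10 ethyl 4-methyl-3,5-dioxoheptanoate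
Product: 11 6-ethyl-4-hydroxy-5-methyl-2H-pyran-2-one
Conditions: DBU (1 equiv), PhMe, reflux; 1 M HCl
Reagents that add atoms: none
Why: Base-mediated lactonisation of a 3,5-dioxo ester: the C5 enolate oxygen attacks the ester carbonyl (6-exo-trig) and loss of ethanol gives the aromatic 4-hydroxy-2-pyrone, which also removes the labile stereocentre of 10.

**Step 7**
Reactants: 7 (2S)-5,7-bis(benzyloxy)-4-oxo-2-phenyl-3,4-dihydro-2H-chromene-8-carbaldehyde; 11 6-ethyl-4-hydroxy-5-methyl-2H-pyran-2-one
Product: 13 (2S)-5,7-bis(benzyloxy)-8-[(6-ethyl-4-hydroxy-5-methyl-2-oxo-2H-pyran-3-yl)methyl]-2-phenyl-2,3-dihydro-4H-chromen-4-one, via arylidene-pyrandione 12 (not isolated)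
Conditions: L-proline (20 mol %), Hantzsch ester (diethyl 2,6-dimethyl-1,4-dihydropyridine-3,5-dicarboxylate, 1.1 equiv), CH2Cl2–EtOH, 25–40 °C
Reagents that add atoms: none
Why: L-Proline turns the C8 aldehyde of 7 into an iminium ion that is attacked by C3 of 11, the CH-acidic carbon between the C2 lactone carbonyl and the C4 enol, and loss of proline gives the arylidene-pyrandione 12 (Knoevenagel condensation), in which the new C–C bond is already in place. 12 is a push–pull, quinone-methide-like acceptor stabilised by O1, O7 and O5 of ring A, and the Hantzsch ester delivers hydride to its exocyclic carbon, after which proton transfer restores the aromatic 4-hydroxy-2-pyrone. The closest known reaction type is the amino-acid-catalysed three-component reductive alkylation of cyclic 1,3-dicarbonyl CH-acids (4-hydroxy-6-methyl-2-pyrone and 4-hydroxycoumarin among them) with aldehydes and Hantzsch ester. No ring is closed and no stereocentre is formed; C2 is only carried through, which the weakly acidic medium (pyrone pKa about 5, no free amine base) and the benzyl caps on O5 and O7 should secure by shutting off retro-oxa-Michael opening and Wessely–Moser scrambling. The step needs cross-selectivity (one flavanone, one carbon, one pyrone), secured because the bridge carbon is already bound to C8 and because fast hydride capture, helped by the two ortho substituents of the aryl group, suppresses the reversible addition of a second pyrone to 12. It also needs chemoselectivity for CHO over the C4 ketone, secured because that ketone is a hindered vinylogous ester that forms no iminium ion and is inert to the Hantzsch ester.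

**Step 8**
Reactants: 13 (2S)-5,7-bis(benzyloxy)-8-[(6-ethyl-4-hydroxy-5-methyl-2-oxo-2H-pyran-3-yl)methyl]-2-phenyl-2,3-dihydro-4H-chromen-4-one
Product: 14 (2S)-8-[(6-ethyl-4-hydroxy-5-methyl-2-oxo-2H-pyran-3-yl)methyl]-5,7-dihydroxy-2-phenyl-2,3-dihydro-4H-chromen-4-one (target)
Conditions: H2 (1 atm), 10 % Pd/C, EtOAc–MeOH, rt, stopped after two equivalents of H2
Reagents that add atoms: none
Why: Catalytic hydrogenolysis of the two primary aryl benzyl ethers is neutral and so should leave C2 untouched, while the secondary, ring-bound C2–O1 bond, the deactivated C4 ketone and the tetrasubstituted pyrone double bond should all react far more slowly.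

**Compound list**
1 | 1-(2,4,6-trihydroxyphenyl)ethan-1-one | CC(=O)c1c(O)cc(O)cc1O | starting material
2 | 3-acetyl-2,4,6-trihydroxybenzaldehyde | CC(=O)c1c(O)cc(O)c(C=O)c1O | intermediate
3 | 3-acetyl-4,6-bis(benzyloxy)-2-hydroxybenzaldehyde | CC(=O)c1c(OCc2ccccc2)cc(OCc2ccccc2)c(C=O)c1O | intermediate
4 | 4,6-bis(benzyloxy)-3-[(E)-3-(dimethylamino)prop-2-enoyl]-2-hydroxybenzaldehyde | CN(C)/C=C/C(=O)c1c(OCc2ccccc2)cc(OCc2ccccc2)c(C=O)c1O | intermediate
5 | 5,7-bis(benzyloxy)-4-oxo-4H-chromene-8-carbaldehyde | O=Cc1c(OCc2ccccc2)cc(OCc2ccccc2)c2c(=O)ccoc12 | intermediate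
6 | phenylboronic acid | OB(O)c1ccccc1 | starting material
7 | (2S)-5,7-bis(benzyloxy)-4-oxo-2-phenyl-3,4-dihydro-2H-chromene-8-carbaldehyde | O=Cc1c(OCc2ccccc2)cc(OCc2ccccc2)c2c1O[C@H](c1ccccc1)CC2=O | intermediate
8 | ethyl 3-oxopentanoate | CCC(=O)CC(=O)OCC | starting material
9 | N-methoxy-N-methylpropanamide | CCC(=O)N(C)OC | starting material
10 | ethyl 4-methyl-3,5-dioxoheptanoate | CCC(=O)C(C)C(=O)CC(=O)OCC | intermediate
11 | 6-ethyl-4-hydroxy-5-methyl-2H-pyran-2-one | CCc1oc(=O)cc(O)c1C | intermediate
12 | 3-{[(2S)-5,7-bis(benzyloxy)-4-oxo-2-phenyl-3,4-dihydro-2H-chromen-8-yl]methylidene}-6-ethyl-5-methyl-2H-pyran-2,4(3H)-dione | CCC1=C(C)C(=O)C(=Cc2c(OCc3ccccc3)cc(OCc3ccccc3)c3c2O[C@H](c2ccccc2)CC3=O)C(=O)O1 | intermediate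
13 | (2S)-5,7-bis(benzyloxy)-8-[(6-ethyl-4-hydroxy-5-methyl-2-oxo-2H-pyran-3-yl)methyl]-2-phenyl-2,3-dihydro-4H-chromen-4-one | CCc1oc(=O)c(Cc2c(OCc3ccccc3)cc(OCc3ccccc3)c3c2O[C@H](c2ccccc2)CC3=O)c(O)c1C | intermediate
14 | (2S)-8-[(6-ethyl-4-hydroxy-5-methyl-2-oxo-2H-pyran-3-yl)methyl]-5,7-dihydroxy-2-phenyl-2,3-dihydro-4H-chromen-4-one | CCc1oc(=O)c(Cc2c(O)cc(O)c3c2O[C@H](c2ccccc2)CC3=O)c(O)c1C | target

Total step count: 8. Longest linear sequence: 6 (steps 1, 2, 3, 4, 7, 8).

**Steps most likely to fail**

**Step 7.**
- What may go wrong: condensation of the doubly ortho-substituted, electron-rich aldehyde may be slow, and long contact with the amino acid may allow retro-oxa-Michael opening of ring C and loss of enantiopurity.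
- Fallback: it sets out from 7 and replaces condensation/hydride transfer by an acid-triggered ionisation.
- The aldehyde is reduced chemoselectively (NaBH4, THF–MeOH, -40 °C) to the benzylic alcohol (2S)-5,7-bis(benzyloxy)-8-(hydroxymethyl)-2-phenyl-2,3-dihydro-4H-chromen-4-one F1.
- F1 is ionised with a catalytic acid (Bi(OTf)3 or TsOH, CH2Cl2–MeNO2, rt) in the presence of 11.
- The cation, stabilised by O1, O7 and O5, is captured at pyrone C3 (dehydrative benzylation of a 1,3-dicarbonyl compound). The route is rejoined at 13.

**Step 4.**
- What may go wrong: the 5,7-dialkoxychromone may insert slowly, phenyl transfer to the aldehyde may compete, or facial selectivity may be insufficient.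
- Fallback: it sets out from 3 and gives up catalytic induction.
- Claisen–Schmidt condensation with excess benzaldehyde (KOH, EtOH, rt) gives the chalcone 4,6-bis(benzyloxy)-2-hydroxy-3-[(E)-3-phenylprop-2-enoyl]benzaldehyde F2.
- Oxa-Michael closure (NaOAc, EtOH, reflux) gives the racemic flavanone 5,7-bis(benzyloxy)-4-oxo-2-phenyl-3,4-dihydro-2H-chromene-8-carbaldehyde F3.
- Preparative chromatography on a chiral phase separates 7 from the (2R)-enantiomer (2R)-5,7-bis(benzyloxy)-4-oxo-2-phenyl-3,4-dihydro-2H-chromene-8-carbaldehyde F4. F4 is returned to F3 by the same NaOAc treatment. The route is rejoined at 7.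

**Step 2.**
- What may go wrong: discrimination between the three phenols may be incomplete, with benzylation of the inner OH or over-benzylation.
- Fallback: it sets out from 1 and reverses the order, so the regiochemistry rests on ortho direction by a single free phenol.
- Bis-benzylation of 1 (BnBr, K2CO3, acetone, reflux) gives 1-[2,4-bis(benzyloxy)-6-hydroxyphenyl]ethan-1-one F5.
- Casnati–Skattebøl ortho-formylation (MgCl2, Et3N, paraformaldehyde, MeCN, reflux) places the aldehyde next to the free OH. The route is rejoined at 3.

**Further compounds**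
F1 | step 7 | (2S)-5,7-bis(benzyloxy)-8-(hydroxymethyl)-2-phenyl-2,3-dihydro-4H-chromen-4-one | OCc1c(OCc2ccccc2)cc(OCc2ccccc2)c2c1O[C@H](c1ccccc1)CC2=O
F2 | step 4 | 4,6-bis(benzyloxy)-2-hydroxy-3-[(E)-3-phenylprop-2-enoyl]benzaldehyde | O=Cc1c(O)c(C(=O)/C=C/c2ccccc2)c(OCc2ccccc2)cc1OCc1ccccc1
F3 | step 4 | racemic 5,7-bis(benzyloxy)-4-oxo-2-phenyl-3,4-dihydro-2H-chromene-8-carbaldehyde | O=Cc1c(OCc2ccccc2)cc(OCc2ccccc2)c2c1OC(c1ccccc1)CC2=O
F4 | step 4 | (2R)-5,7-bis(benzyloxy)-4-oxo-2-phenyl-3,4-dihydro-2H-chromene-8-carbaldehyde | O=Cc1c(OCc2ccccc2)cc(OCc2ccccc2)c2c1O[C@@H](c1ccccc1)CC2=O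
F5 | step 2 | 1-[2,4-bis(benzyloxy)-6-hydroxyphenyl]ethan-1-one | CC(=O)c1c(O)cc(OCc2ccccc2)cc1OCc1ccccc1
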